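**Retrosynthetic overview** (C1 is the chain carbon bonded to ring A; C5 is the carbinol carbon)
1. The target comes from global acidic deprotection of a MOM/TBS-protected chalcone, which comes from a Claisen–Schmidt condensation of benzaldehyde with a ring A methyl ketone.
2. Key disconnection: the C1–C2 (diarylmethine–vinyl) bond, made by an enantioconvergent nickel-catalysed radical coupling of a racemic diarylmethyl chloride with an alkenylzirconocene. This sets C1 by catalyst control.
3. The diarylmethanol precursor comes from an aryl Grignard reagent (from 4-iodophenol) and a ring A keto aldehyde, itself made from resorcinol by C–H borylation/methoxylation and a one-pot double directed lithiation.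
4. The alkyne partner comes from a Heck reaction of the same aryl iodide with allyl alcohol, then Brown asymmetric propargylation (sets C5) and silylation.
5. No ring is formed: the four benzene rings come from resorcinol, 4-iodophenol (used twice) and benzaldehyde.

Assumption: the reagent antipodes named in steps 7 and 9 are those expected to give (5R) and (1S); each is checked on the first run (Mosher ester; comparison with the C1 epimer) and the mirror-image reagent or ligand is used if the opposite sense is found.

**Step 1**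
Reactants: 1 resorcinol
Product: 2 1,3-bis(methoxymethoxy)benzene
Conditions: NaH (2.4 equiv), MOMCl (2.4 equiv), DMF, 0 °C → rt
Reagents that add atoms: chloromethyl methyl ether (MOMCl), COCCl
Why: Double Williamson O-alkylation of the bis-phenoxide; the MOM ethers later act as ortho-directing groups and as acid-labile protection.

**Step 2**
Reactants: 2 1,3-bis(methoxymethoxy)benzene
Product: 4 1-methoxy-3,5-bis(methoxymethoxy)benzene, via arylboronate 3 (not isolated)
Conditions: [Ir(OMe)(cod)]2 (1.5 mol%), dtbpy (3 mol%), B2pin2 (1.0 equiv), THF, 80 °C; evaporate; then Cu(OAc)2 (20 mol%), DMAP (40 mol%), 4 Å MS, MeOH, O2 (1 atm), 50 °C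
Reagents that add atoms: methanol, CO
Why: Sterically controlled iridium-catalysed C–H borylation occurs only at C5, the one C–H without an ortho substituent, and the aryl boronate is then turned into the methyl ether by copper-catalysed aerobic Chan–Lam etherification in methanol.

**Step 3**
Reactants: 4 1-methoxy-3,5-bis(methoxymethoxy)benzene
Product: 8 3-acetyl-4-methoxy-2,6-bis(methoxymethoxy)benzaldehyde, via aryllithium 5 (not isolated), via lithium amino alkoxide 6 (not isolated), via ring-lithiated amino alkoxide 7 (not isolated)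
Conditions: n-BuLi (1.05 equiv), THF, 0 °C, 1 h; DMF (1.1 equiv), −78 → 0 °C; TMEDA, s-BuLi (1.5 equiv), −78 → −40 °C; N-methoxy-N-methylacetamide (2 equiv), −78 → 0 °C; sat. aq. NH4Cl
Reagents that add atoms: N,N-dimethylformamide, CN(C)C=O; N-methoxy-N-methylacetamide, CC(=O)N(C)OC
Why: Directed ortho-metalation goes first to the position flanked by the two OMOM groups, formylation leaves the lithium α-amino alkoxide 6 as an in situ protected aldehyde (Comins-type), a second directed ortho-metalation then takes the only remaining kind of ring position (between OMOM and OMe), and the Weinreb amide gives the methyl ketone without over-addition.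

**Step 4**
Reactants: 9 4-iodophenol
Product: 10 1-iodo-4-(methoxymethoxy)benzene
Conditions: NaH (1.2 equiv), MOMCl (1.2 equiv), DMF, 0 °C → rt
Reagents that add atoms: chloromethyl methyl ether (MOMCl), COCCl
Why: Williamson O-alkylation; the MOM ether tolerates the Grignard, Heck, peroxide and hydroxide conditions that follow, and 10 serves both aryl fragments.

**Step 5**
Reactants: 10 1-iodo-4-(methoxymethoxy)benzene; 8 3-acetyl-4-methoxy-2,6-bis(methoxymethoxy)benzaldehyde
Product: 12 rac-1-{3-[hydroxy(4-(methoxymethoxy)phenyl)methyl]-6-methoxy-2,4-bis(methoxymethoxy)phenyl}ethan-1-one, via aryl Grignard reagent 11 (not isolated)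
Conditions: 10 (1.15 equiv), i-PrMgCl·LiCl (1.1 equiv), THF, 0 °C → rt, 2 h; then 8, THF, −78 → −40 °C; sat. aq. NH4Cl
Reagents that add atoms: none
Why: Iodine–magnesium exchange gives the aryl Grignard reagent, which adds at −78 °C to the chelation-activated aldehyde much faster than to the twisted, di-ortho-substituted methyl ketone (chemoselective 1,2-addition); the carbinol centre is left racemic because step 9 is stereoconvergent.

**Step 6**
Reactants: 10 1-iodo-4-(methoxymethoxy)benzene; 13 allyl alcohol
Product: 14 3-[4-(methoxymethoxy)phenyl]propanal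
Conditions: Pd(OAc)2 (3 mol%), n-Bu4NCl (1 equiv), NaHCO3 (2.5 equiv), DMF, 45 °C
Reagents that add atoms: none
Why: Heck arylation of allyl alcohol under Jeffery conditions: insertion at the terminal carbon, β-hydride elimination toward the carbinol and tautomerisation give the 3-arylpropanal directly.

**Step 7**
Reactants: 14 3-[4-(methoxymethoxy)phenyl]propanal; 15 propargyl bromide
Product: 18 (3R)-1-[4-(methoxymethoxy)phenyl]hex-5-yn-3-ol, via allenylmagnesium bromide 16 (not isolated), via B-allenyldiisopinocampheylborane 17 (not isolated)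
Conditions: 15, Mg, HgCl2 (1 mol%), Et2O, 0 °C; (−)-Ipc2BOMe [from (+)-α-pinene], Et2O, −78 °C → rt; 14, −78 °C, 3 h; then NaOH, H2O2, 0 °C → rt
Reagents that add atoms: none
Why: Brown asymmetric propargylation: the allenylborane adds through a closed six-membered chair transition state (SE2') to the Si face of the aldehyde, giving only the homopropargylic alcohol with the (R) configuration at the future C5.

**Step 8**
Reactants: 18 (3R)-1-[4-(methoxymethoxy)phenyl]hex-5-yn-3-ol
Product: 19 tert-butyl{[(3R)-1-[4-(methoxymethoxy)phenyl]hex-5-yn-3-yl]oxy}dimethylsilane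
Conditions: TBSCl (1.3 equiv), imidazole (2.5 equiv), DMF, rt
Reagents that add atoms: tert-butyldimethylsilyl chloride (TBSCl), CC(C)(C)[Si](C)(C)Cl
Why: Standard imidazole-promoted O-silylation, which keeps the alcohol away from the Zr–H reagent and from the electrophilic chloride of step 9 without touching the stereocentre.

**Step 9 (key step)**
Reactants: 12 rac-1-{3-[hydroxy(4-(methoxymethoxy)phenyl)methyl]-6-methoxy-2,4-bis(methoxymethoxy)phenyl}ethan-1-one; 19 tert-butyl{[(3R)-1-[4-(methoxymethoxy)phenyl]hex-5-yn-3-yl]oxy}dimethylsilane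
Product: 22 1-{3-[(1S,2E,5R)-5-{[tert-butyl(dimethyl)silyl]oxy}-1,7-bis[4-(methoxymethoxy)phenyl]hept-2-en-1-yl]-6-methoxy-2,4-bis(methoxymethoxy)phenyl}ethan-1-one, via benzhydryl chloride 20 (not isolated), via alkenylzirconocene chloride 21 (not isolated)
Conditions: 12, 1-chloro-N,N,2-trimethylprop-1-en-1-amine (1.1 equiv), DME, 0 °C, 30 min; separately 19 (1.5 equiv), Cp2Zr(H)Cl (1.4 equiv), THF, rt, 45 min; both solutions added to NiCl2(dme) (8 mol%), (3aR,3a'R,8aS,8a'S)-2,2'-(cyclopropane-1,1-diyl)bis(3a,8a-dihydro-8H-indeno[1,2-d]oxazole) (10 mol%), DME/THF, 0 °C, 24 h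
Reagents that add atoms: none
Why: Proposed new method: a monovalent nickel–bis(oxazoline) species abstracts chlorine from racemic 20 to give a planar, hindered diarylmethyl radical (both enantiomers converge), which is captured by the chiral alkenylnickel complex formed by transmetalation from the (E)-alkenylzirconocene 21 (syn, terminal hydrozirconation), and the trivalent nickel intermediate reductively eliminates to form C1–C2 with retention of the E geometry; the ligand pocket distinguishes the twisted 2,6-dioxygenated ring A from the flat para-substituted phenyl and so sets C1 (S) independently of the remote C5 centre; the closest known reactions are the stereoconvergent nickel/bis(oxazoline) couplings of racemic α-bromo ketones with alkenylzirconocenes and of racemic secondary benzylic halides with organozinc reagents, and the asymmetric nickel-catalysed reductive alkenylation of benzylic chlorides.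

**Step 10**
Reactants: 22 1-{3-[(1S,2E,5R)-5-{[tert-butyl(dimethyl)silyl]oxy}-1,7-bis[4-(methoxymethoxy)phenyl]hept-2-en-1-yl]-6-methoxy-2,4-bis(methoxymethoxy)phenyl}ethan-1-one; 23 benzaldehyde
Product: 24 (2E)-1-{3-[(1S,2E,5R)-5-{[tert-butyl(dimethyl)silyl]oxy}-1,7-bis[4-(methoxymethoxy)phenyl]hept-2-en-1-yl]-6-methoxy-2,4-bis(methoxymethoxy)phenyl}-3-phenylprop-2-en-1-one
Conditions: 23 (3 equiv), KOH (10 equiv), EtOH/H2O 4:1, rt, 36 h
Reagents that add atoms: none
Why: Claisen–Schmidt (crossed aldol) condensation: the methyl ketone enolate adds to non-enolisable benzaldehyde and E1cB dehydration gives the (E)-enone; MOM and alkyl TBS ethers are base-stable and the C1–H (triarylmethane-like, not α to a carbonyl) is not deprotonated, so C1 is not scrambled.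

**Step 11**
Reactants: 24 (2E)-1-{3-[(1S,2E,5R)-5-{[tert-butyl(dimethyl)silyl]oxy}-1,7-bis[4-(methoxymethoxy)phenyl]hept-2-en-1-yl]-6-methoxy-2,4-bis(methoxymethoxy)phenyl}-3-phenylprop-2-en-1-one
Product: 25 target
Conditions: HCl (1.5 M in MeOH/H2O 9:1), 0 °C → rt, 2–4 h; pH 6 buffer
Reagents that add atoms: none
Why: Acid-catalysed methanolysis of the four MOM acetals and the silyl ether at room temperature, conditions used for closely related hydroxy-methoxychalcones (xanthohumol type) where flavanone cyclisation is slow; the acyl group on ring A disfavours ipso-protonation and so protects the C1–ring A bond and the C1 configuration.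

**Compound list**
1 | resorcinol | Oc1cccc(O)c1 | starting material
2 | 1,3-bis(methoxymethoxy)benzene | COCOc1cccc(OCOC)c1 | intermediate
3 | 2-[3,5-bis(methoxymethoxy)phenyl]-4,4,5,5-tetramethyl-1,3,2-dioxaborolane | COCOc1cc(OCOC)cc(c1)B1OC(C)(C)C(C)(C)O1 | intermediate
4 | 1-methoxy-3,5-bis(methoxymethoxy)benzene | COCOc1cc(OC)cc(OCOC)c1 | intermediate
5 | [4-methoxy-2,6-bis(methoxymethoxy)phenyl]lithium | [Li]c1c(OCOC)cc(OC)cc1OCOC | intermediate
6 | lithium (dimethylamino)[4-methoxy-2,6-bis(methoxymethoxy)phenyl]methanolate | [Li]OC(N(C)C)c1c(OCOC)cc(OC)cc1OCOC | intermediate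
7 | lithium (dimethylamino)[3-lithio-4-methoxy-2,6-bis(methoxymethoxy)phenyl]methanolate | [Li]OC(N(C)C)c1c(OCOC)cc(OC)c([Li])c1OCOC | intermediate
8 | 3-acetyl-4-methoxy-2,6-bis(methoxymethoxy)benzaldehyde | COCOc1cc(OC)c(C(C)=O)c(OCOC)c1C=O | intermediate
9 | 4-iodophenol | Oc1ccc(I)cc1 | starting material
10 | 1-iodo-4-(methoxymethoxy)benzene | COCOc1ccc(I)cc1 | intermediate
11 | [4-(methoxymethoxy)phenyl]magnesium chloride (LiCl complex) | COCOc1ccc([Mg]Cl)cc1 | intermediate
12 | rac-1-{3-[hydroxy(4-(methoxymethoxy)phenyl)methyl]-6-methoxy-2,4-bis(methoxymethoxy)phenyl}ethan-1-one | COCOc1ccc(cc1)C(O)c1c(OCOC)cc(OC)c(C(C)=O)c1OCOC | intermediate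
13 | allyl alcohol (prop-2-en-1-ol) | C=CCO | starting material
14 | 3-[4-(methoxymethoxy)phenyl]propanal | COCOc1ccc(CCC=O)cc1 | intermediate
15 | propargyl bromide (3-bromoprop-1-yne) | C#CCBr | starting material
16 | allenylmagnesium bromide | C=C=C[Mg]Br | intermediate
17 | B-allenyldiisopinocampheylborane [from (−)-Ipc2BOMe] | C=C=CB([C@@H]1C[C@@H]2C[C@H]([C@H]1C)C2(C)C)[C@@H]1C[C@@H]2C[C@H]([C@H]1C)C2(C)C | intermediate
18 | (3R)-1-[4-(methoxymethoxy)phenyl]hex-5-yn-3-ol | C#CC[C@H](O)CCc1ccc(OCOC)cc1 | intermediate
19 | tert-butyl{[(3R)-1-[4-(methoxymethoxy)phenyl]hex-5-yn-3-yl]oxy}dimethylsilane | C#CC[C@H](O[Si](C)(C)C(C)(C)C)CCc1ccc(OCOC)cc1 | intermediate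
20 | rac-1-{3-[chloro(4-(methoxymethoxy)phenyl)methyl]-6-methoxy-2,4-bis(methoxymethoxy)phenyl}ethan-1-one | COCOc1ccc(cc1)C(Cl)c1c(OCOC)cc(OC)c(C(C)=O)c1OCOC | intermediate
21 | chlorobis(cyclopentadienyl)[(1E,4R)-4-{[tert-butyl(dimethyl)silyl]oxy}-6-[4-(methoxymethoxy)phenyl]hex-1-en-1-yl]zirconium | Cl[Zr](/C=C/C[C@H](O[Si](C)(C)C(C)(C)C)CCc1ccc(OCOC)cc1)(C1C=CC=C1)C1C=CC=C1 | intermediate
22 | 1-{3-[(1S,2E,5R)-5-{[tert-butyl(dimethyl)silyl]oxy}-1,7-bis[4-(methoxymethoxy)phenyl]hept-2-en-1-yl]-6-methoxy-2,4-bis(methoxymethoxy)phenyl}ethan-1-one | COc1cc(OCOC)c([C@@H](/C=C/C[C@H](O[Si](C)(C)C(C)(C)C)CCc2ccc(OCOC)cc2)c2ccc(OCOC)cc2)c(OCOC)c1C(C)=O | intermediate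
23 | benzaldehyde | O=Cc1ccccc1 | starting material
24 | (2E)-1-{3-[(1S,2E,5R)-5-{[tert-butyl(dimethyl)silyl]oxy}-1,7-bis[4-(methoxymethoxy)phenyl]hept-2-en-1-yl]-6-methoxy-2,4-bis(methoxymethoxy)phenyl}-3-phenylprop-2-en-1-one | COc1cc(OCOC)c([C@@H](/C=C/C[C@H](O[Si](C)(C)C(C)(C)C)CCc2ccc(OCOC)cc2)c2ccc(OCOC)cc2)c(OCOC)c1C(=O)/C=C/c1ccccc1 | intermediate
25 | (2E)-1-{2,4-dihydroxy-3-[(1S,2E,5R)-5-hydroxy-1,7-bis(4-hydroxyphenyl)hept-2-en-1-yl]-6-methoxyphenyl}-3-phenylprop-2-en-1-one | COc1cc(O)c([C@@H](/C=C/C[C@H](O)CCc2ccc(O)cc2)c2ccc(O)cc2)c(O)c1C(=O)/C=C/c1ccccc1 | target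

**Totals**
Total step count: 11.
Longest linear sequence: 7 steps (1, 2, 3, 5, 9, 10, 11; the branch 4, 6, 7, 8, 9, 10, 11 is equally long).

**Three steps most likely to fail**

Step 9 (nickel-catalysed radical alkenylation). Likely failure modes are:
- ionisation of chloride 20 with capture by an ortho MOM oxygen;
- homodimerisation of the diarylmethyl radical;
- uncatalysed, racemic alkenyl transfer from zirconium;
- too little discrimination between the two aryl groups (the C1 epimers are diastereomers because of C5 and can be separated by chromatography).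

The fallback sets out from 19 and 12 and comes back at 22. Alkyne 19 is hydrozirconated as before (Cp2Zr(H)Cl, THF) and 21 is quenched with N-bromosuccinimide to give the isolated vinyl bromide {[(3R,5E)-6-bromo-1-[4-(methoxymethoxy)phenyl]hex-5-en-3-yl]oxy}(tert-butyl)dimethylsilane F1. Alcohol 12 is converted into chloride 20 as in step 9. Compounds 20 and F1, now two electrophiles, are joined in an asymmetric reductive cross-electrophile coupling (NiCl2(dme) 10 mol%, the same bis(oxazoline) ligand, Mn powder, NaI, DMA, 0 °C) to give 22. No organometallic nucleophile is present, so the polar background reaction disappears, and this is the manifold with the closest precedent for benzylic chloride/vinyl bromide pairs.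

Step 3 (one-pot double directed lithiation). Risks are incomplete regiocontrol in the first lithiation and incomplete second lithiation of the amino alkoxide. The fallback sets out from 4 and comes back at 8, and replaces the second lithiation by electrophilic substitution and cross-coupling. Compound 4 is lithiated (n-BuLi, THF, 0 °C) and formylated with DMF, and the aldehyde 4-methoxy-2,6-bis(methoxymethoxy)benzaldehyde F2 is isolated. Bromination with N-bromosuccinimide (MeCN, 0 °C) gives 3-bromo-4-methoxy-2,6-bis(methoxymethoxy)benzaldehyde F3, since the two free ring positions are equivalent. Stille coupling with tributyl(1-ethoxyvinyl)stannane (Pd(PPh3)4, toluene, 100 °C) gives 3-(1-ethoxyethenyl)-4-methoxy-2,6-bis(methoxymethoxy)benzaldehyde F4. Brief hydrolysis of the enol ether (oxalic acid on wet silica, CH2Cl2, rt) gives 8.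

Step 11 (global acidic deprotection of the chalcone). Risks are flavanone formation or methanol addition at the enone and acid-induced loss of configuration at C1. The fallback sets out from 22 and comes back at 25, and reverses the order of the last two operations. The methyl ketone 22, which has no enone, is deprotected with HCl in MeOH (0 °C → rt) to 1-{2,4-dihydroxy-3-[(1S,2E,5R)-5-hydroxy-1,7-bis(4-hydroxyphenyl)hept-2-en-1-yl]-6-methoxyphenyl}ethan-1-one F5. The free polyphenol F5 is then condensed with benzaldehyde 23 under Claisen–Schmidt conditions with a large excess of aqueous KOH in EtOH (rt, 48–72 h), followed by acidification to pH 5 at 0 °C, to give 25 without any acid treatment of the chalcone.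

**Further compounds**
F1 | step 9 | {[(3R,5E)-6-bromo-1-[4-(methoxymethoxy)phenyl]hex-5-en-3-yl]oxy}(tert-butyl)dimethylsilane | Br/C=C/C[C@H](O[Si](C)(C)C(C)(C)C)CCc1ccc(OCOC)cc1
F2 | step 3 | 4-methoxy-2,6-bis(methoxymethoxy)benzaldehyde | COc1cc(OCOC)c(C=O)c(OCOC)c1
F3 | step 3 | 3-bromo-4-methoxy-2,6-bis(methoxymethoxy)benzaldehyde | COc1cc(OCOC)c(C=O)c(OCOC)c1Br
F4 | step 3 | 3-(1-ethoxyethenyl)-4-methoxy-2,6-bis(methoxymethoxy)benzaldehyde | CCOC(=C)c1c(OC)cc(OCOC)c(C=O)c1OCOC
F5 | step 11 | 1-{2,4-dihydroxy-3-[(1S,2E,5R)-5-hydroxy-1,7-bis(4-hydroxyphenyl)hept-2-en-1-yl]-6-methoxyphenyl}ethan-1-one | COc1cc(O)c([C@@H](/C=C/C[C@H](O)CCc2ccc(O)cc2)c2ccc(O)cc2)c(O)c1C(C)=O
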